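**Retrosynthetic overview**
- The strategy rests on the E exocyclic C5=C6 alkene of the butenolide ring (O1, C2, C3, C4, C5), in which C7 lies cis to C4. It is stored as an erythro (anti) C5–O/C6–O pair and released last by anti-elimination of C5–H/C6–OTf from the 4-O-palmitoyl tetronate 23.
- The tetronic acid ring, the only ring made, is closed by Dieckmann formation of C3–C4 from the O5-propanoate methyl ester 19, with O6 blocked as its triethylsilyl ether.
- 19 comes from the anti diol 15, made by hydroxylation of the dianion of β-hydroxy ester 13; 13 comes from acid 9 by two-carbon homologation to β-keto ester 12 and asymmetric ketone hydrogenation.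
- Acid 9 (C7 stereocentre) comes from asymmetric hydrogenation of the (E)-2-methyl-2-enoic acid 8. Compound 8 is built from farnesyl acetate by terminal allylic oxidation and copper-catalysed coupling of the allylic acetate with (furan-3-ylmethyl)magnesium chloride (C17–C18).
- Ring order: furan (bought), then the butenolide (step 12).

Key step: step 12

Assumption: the facial sense of the hydrogenation in step 6 is taken from the tiglic acid model, on which the (S)-configured ligand should give the 2S acid (otherwise the antipodal ligand is used). Numbering throughout: butenolide O1, C2 (C=O), C3 (Me), C4 (O-acyl), C5; chain C6 to C18; furan carbon C19.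

**Step 1**
Reactants: 1 furan-3-ylmethanol
Product: 2 3-(chloromethyl)furan
Conditions: SOCl2, pyridine, Et2O, 0 °C; used at once
Reagents that add atoms: thionyl chloride, O=S(Cl)Cl
Why: Chlorodehydroxylation through the chlorosulfite (SN2 by chloride) should give the primary chloride, with pyridine taking up HCl so that the acid-sensitive furan is spared.

**Step 2**
Reactants: 3 (2E,6E)-farnesyl acetate
Product: 4 (2E,6E,10E)-12-hydroxy-3,7,11-trimethyldodeca-2,6,10-trien-1-yl acetate
Conditions: SeO2 (cat.), tBuOOH, salicylic acid (cat.), CH2Cl2, 0 °C to rt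
Reagents that add atoms: selenium dioxide, O=[Se]=O (oxygen donor, turned over by tert-butyl hydroperoxide, CC(C)(C)OO)
Why: Riley allylic oxidation (ene reaction of SeO2, then [2,3]-sigmatropic shift) should hydroxylate the E-methyl group of the terminal, most electron-rich trisubstituted alkene with E geometry, the C2=C3 alkene being deactivated by its allylic acetate.

**Step 3**
Reactants: 2 3-(chloromethyl)furan; 4 (2E,6E,10E)-12-hydroxy-3,7,11-trimethyldodeca-2,6,10-trien-1-yl acetate
Product: 6 (2E,6E,10E)-13-(furan-3-yl)-2,6,10-trimethyltrideca-2,6,10-trien-1-ol, via (furan-3-ylmethyl)magnesium chloride 5 (not isolated)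
Conditions: 2 (3 equiv), Mg turnings, THF, 0 °C to rt; then 4, Li2CuCl4 (3 mol %), THF, −78 to 0 °C; aq. NH4Cl
Reagents that add atoms: none
Why: Copper-catalysed SN2 allylic substitution of the primary allylic acetate by the Grignard reagent (one equivalent is spent on the free hydroxyl) should form C17–C18 with retention of the E alkene, since γ-attack would have to create a quaternary carbon.

**Step 4**
Reactants: 6 (2E,6E,10E)-13-(furan-3-yl)-2,6,10-trimethyltrideca-2,6,10-trien-1-ol
Product: 7 (2E,6E,10E)-13-(furan-3-yl)-2,6,10-trimethyltrideca-2,6,10-trienal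
Conditions: MnO2 (activated, excess), CH2Cl2, rt
Reagents that add atoms: none
Why: Allylic alcohol oxidation on MnO2 is selective for the allylic carbinol and should leave the furan, the isolated alkenes and the E geometry untouched.

**Step 5**
Reactants: 7 (2E,6E,10E)-13-(furan-3-yl)-2,6,10-trimethyltrideca-2,6,10-trienal
Product: 8 (2E,6E,10E)-13-(furan-3-yl)-2,6,10-trimethyltrideca-2,6,10-trienoic acid
Conditions: AgNO3, NaOH, EtOH/H2O, 0 °C to rt; then cold 1 M HCl to pH 3
Reagents that add atoms: sodium hydroxide, [Na+].[OH-]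
Why: Silver oxide oxidation (Ag2O formed in the flask, Tollens type) converts the enal to the carboxylate without electrophilic halogen or peracid, so the furan and the alkenes should survive.

**Step 6**
Reactants: 8 (2E,6E,10E)-13-(furan-3-yl)-2,6,10-trimethyltrideca-2,6,10-trienoic acid
Product: 9 (2S,6E,10E)-13-(furan-3-yl)-2,6,10-trimethyltrideca-6,10-dienoic acid
Conditions: Ru(OAc)2[(S)-H8-BINAP] (1 mol %), H2 (2–4 atm), MeOH, rt
Reagents that add atoms: none
Why: Carboxylate-directed Noyori-type asymmetric hydrogenation reduces only the alkene conjugated to the ruthenium-bound carboxylate; the ligand selects the enantiotopic face and should set C7 as S, while the isolated trisubstituted alkenes and the furan do not bind.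

**Step 7**
Reactants: 9 (2S,6E,10E)-13-(furan-3-yl)-2,6,10-trimethyltrideca-6,10-dienoic acid; 10 methyl potassium malonate
Product: 12 methyl (4S,8E,12E)-15-(furan-3-yl)-4,8,12-trimethyl-3-oxopentadeca-8,12-dienoate, via acyl imidazolide 11 (not isolated)
Conditions: 1,1'-carbonyldiimidazole, THF, rt; then 10, MgCl2, Et3N, THF/MeCN, rt to 40 °C; cold 1 M HCl
Reagents that add atoms: none
Why: Masamune–Brooks homologation: the acyl imidazolide C-acylates the magnesium enolate of the malonate half-ester and decarboxylation follows, under near-neutral conditions that should not epimerise C7 (the product enolises between its two carbonyls, not toward C7).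

**Step 8**
Reactants: 12 methyl (4S,8E,12E)-15-(furan-3-yl)-4,8,12-trimethyl-3-oxopentadeca-8,12-dienoate
Product: 13 methyl (3R,4S,8E,12E)-15-(furan-3-yl)-3-hydroxy-4,8,12-trimethylpentadeca-8,12-dienoate
Conditions: RuCl2[(S)-BINAP] (1 mol %), H2 (4 atm), MeOH, 60 °C
Reagents that add atoms: none
Why: Noyori asymmetric hydrogenation of the β-keto ester through its ruthenium chelate should set C6 under catalyst control (the same spatial sense as (S)-methyl 3-hydroxybutanoate from methyl acetoacetate), unfunctionalised trisubstituted alkenes being inert to this catalyst; a C6 epimer would do no harm, because after step 9 it is the other erythro pair and leads to the same alkene.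

**Step 9**
Reactants: 13 methyl (3R,4S,8E,12E)-15-(furan-3-yl)-3-hydroxy-4,8,12-trimethylpentadeca-8,12-dienoate
Product: 15 methyl (2S,3S,4S,8E,12E)-15-(furan-3-yl)-2,3-dihydroxy-4,8,12-trimethylpentadeca-8,12-dienoate, via dilithium enolate alkoxide 14 (not isolated)
Conditions: LiN(iPr)2 (2.3 equiv), THF, −78 to −20 °C; then cannulated into 2-(benzenesulfonyl)-3-phenyloxaziridine, THF, −78 °C; aq. NH4Cl
Reagents that add atoms: 2-(benzenesulfonyl)-3-phenyloxaziridine, O=S(=O)(c1ccccc1)N1OC1c1ccccc1
Why: Fráter–Seebach dianion chemistry combined with Davis oxidation: in the six-membered lithium chelate the electrophilic oxygen reaches C5 on the face opposite the C6 substituent, which should give the 5,6-anti (erythro) diol.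

**Step 10**
Reactants: 15 methyl (2S,3S,4S,8E,12E)-15-(furan-3-yl)-2,3-dihydroxy-4,8,12-trimethylpentadeca-8,12-dienoate; 16 propanoyl chloride
Product: 18 methyl (2S,3S,4S,8E,12E)-15-(furan-3-yl)-3-hydroxy-4,8,12-trimethyl-2-(propanoyloxy)pentadeca-8,12-dienoate, via dibutylstannylene acetal 17 (not isolated)
Conditions: Bu2SnO (1.05 equiv), toluene, reflux (Dean–Stark); then 16 (1.05 equiv), 0 °C
Reagents that add atoms: none
Why: Stannylene-acetal-mediated monoacylation should occur at O5, the more acidic oxygen next to the ester and the less hindered one (O6 is flanked by the branched C7), under neutral conditions that do not induce acyl migration.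

**Step 11**
Reactants: 18 methyl (2S,3S,4S,8E,12E)-15-(furan-3-yl)-3-hydroxy-4,8,12-trimethyl-2-(propanoyloxy)pentadeca-8,12-dienoate
Product: 19 methyl (2S,3S,4S,8E,12E)-15-(furan-3-yl)-4,8,12-trimethyl-2-(propanoyloxy)-3-[(triethylsilyl)oxy]pentadeca-8,12-dienoate
Conditions: Et3SiOTf, 2,6-lutidine, CH2Cl2, −78 °C
Reagents that add atoms: triethylsilyl trifluoromethanesulfonate, CC[Si](CC)(CC)OS(=O)(=O)C(F)(F)F
Why: Silylation with the silyl triflate and a hindered pyridine base is fast at −78 °C even at the hindered C6 hydroxyl, which should leave no time for O5 to O6 propanoyl migration.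

**Step 12**
Reactants: 19 methyl (2S,3S,4S,8E,12E)-15-(furan-3-yl)-4,8,12-trimethyl-2-(propanoyloxy)-3-[(triethylsilyl)oxy]pentadeca-8,12-dienoate
Product: 20 (5S)-5-[(1S,2S,6E,10E)-13-(furan-3-yl)-2,6,10-trimethyl-1-[(triethylsilyl)oxy]trideca-6,10-dien-1-yl]-4-hydroxy-3-methylfuran-2(5H)-one
Conditions: LiN(SiMe3)2 (2.5 equiv), THF, −78 °C (to −40 °C if slow); AcOH quench at −78 °C
Reagents that add atoms: none
Why: LiN(SiMe3)2 removes a proton from the unhindered CH2 of the O5-propanoate, the enolate carbon C3 adds to the neighbouring methyl ester carbonyl C4 with loss of methoxide, and the second equivalent of base turns the dione at once into the lithium tetronate, which makes the closure irreversible. The closest known reaction type is the Dieckmann (Claisen-type) cyclisation of α-acyloxy esters to 3-alkyl tetronic acids. The ring O1–C2–C3–C4–C5 closes by 5-exo-trig acyl substitution through the new C3–C4 bond. No stereocentre is created (C3 ends as sp2), and C5, C6 and C7 are carried through unchanged. The step needs enolisation of the propanoate in preference to removal of C5–H, which would epimerise C5 or expel the C6 silyloxide; the bulky amide base at −78 °C, the shielded tertiary C5–H next to the silyloxy-bearing carbon and the non-acidic C5–H of the tetronate anion should secure this. The silyl group on O6 excludes acyl migration and six-membered closure, and the alkenes and the furan are inert to the amide base.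

**Step 13**
Reactants: 20 (5S)-5-[(1S,2S,6E,10E)-13-(furan-3-yl)-2,6,10-trimethyl-1-[(triethylsilyl)oxy]trideca-6,10-dien-1-yl]-4-hydroxy-3-methylfuran-2(5H)-one; 21 hexadecanoyl chloride
Product: 22 (2S)-2-[(1S,2S,6E,10E)-13-(furan-3-yl)-2,6,10-trimethyl-1-[(triethylsilyl)oxy]trideca-6,10-dien-1-yl]-4-methyl-5-oxo-2,5-dihydrofuran-3-yl hexadecanoate
Conditions: 21 (1.1 equiv), Et3N, CH2Cl2, −20 to 0 °C
Reagents that add atoms: none
Why: The tetronate anion formed with Et3N should be acylated on O4 by the hard acid chloride (C3 is already substituted) to give the enol ester, and no nucleophilic catalyst is added so that no O to C acyl shift is induced.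

**Step 14**
Reactants: 22 (2S)-2-[(1S,2S,6E,10E)-13-(furan-3-yl)-2,6,10-trimethyl-1-[(triethylsilyl)oxy]trideca-6,10-dien-1-yl]-4-methyl-5-oxo-2,5-dihydrofuran-3-yl hexadecanoate
Product: 23 (2S)-2-[(1S,2S,6E,10E)-13-(furan-3-yl)-1-hydroxy-2,6,10-trimethyltrideca-6,10-dien-1-yl]-4-methyl-5-oxo-2,5-dihydrofuran-3-yl hexadecanoate
Conditions: HF·pyridine, pyridine, THF, 0 °C; cold aq. NaHCO3; crude 23 taken on at once
Reagents that add atoms: none
Why: Fluoride-driven cleavage of the secondary triethylsilyl ether (strong Si–F bond) in the weakly acidic HF·pyridine medium should free the C6 hydroxyl while the enol ester, the alkenes and the furan stay intact.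

**Step 15**
Reactants: 23 (2S)-2-[(1S,2S,6E,10E)-13-(furan-3-yl)-1-hydroxy-2,6,10-trimethyltrideca-6,10-dien-1-yl]-4-methyl-5-oxo-2,5-dihydrofuran-3-yl hexadecanoate
Product: 25 (2E)-2-[(2S,6E,10E)-13-(furan-3-yl)-2,6,10-trimethyltrideca-6,10-dien-1-ylidene]-4-methyl-5-oxo-2,5-dihydrofuran-3-yl hexadecanoate, via C6 triflate 24 (not isolated)
Conditions: Tf2O (1.3 equiv), pyridine (5 equiv), CH2Cl2, −78 °C to rt
Reagents that add atoms: none
Why: Triflation followed by pyridine-induced E2 anti-elimination, a known route from γ-(α-hydroxyalkyl)butenolides to γ-alkylidenebutenolides: in the erythro 5S,6S triflate the conformer with C5–H anti-periplanar to C6–OTf holds C7 on the side of C4, so the E C5=C6 alkene should form, pyridine being too weak a base to generate a free C5 carbanion, and C7 is not touched.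

**Compound list**
1 | furan-3-ylmethanol | OCc1ccoc1 | starting material
2 | 3-(chloromethyl)furan | ClCc1ccoc1 | intermediate
3 | (2E,6E)-farnesyl acetate, (2E,6E)-3,7,11-trimethyldodeca-2,6,10-trien-1-yl acetate | CC(C)=CCC/C(C)=C/CC/C(C)=C/COC(C)=O | starting material
4 | (2E,6E,10E)-12-hydroxy-3,7,11-trimethyldodeca-2,6,10-trien-1-yl acetate | OC/C(C)=C/CC/C(C)=C/CC/C(C)=C/COC(C)=O | intermediate
5 | (furan-3-ylmethyl)magnesium chloride | Cl[Mg]Cc1ccoc1 | intermediate (not isolated)
6 | (2E,6E,10E)-13-(furan-3-yl)-2,6,10-trimethyltrideca-2,6,10-trien-1-ol | OC/C(C)=C/CC/C(C)=C/CC/C(C)=C/CCc1ccoc1 | intermediate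
7 | (2E,6E,10E)-13-(furan-3-yl)-2,6,10-trimethyltrideca-2,6,10-trienal | O=C/C(C)=C/CC/C(C)=C/CC/C(C)=C/CCc1ccoc1 | intermediate
8 | (2E,6E,10E)-13-(furan-3-yl)-2,6,10-trimethyltrideca-2,6,10-trienoic acid | OC(=O)/C(C)=C/CC/C(C)=C/CC/C(C)=C/CCc1ccoc1 | intermediate
9 | (2S,6E,10E)-13-(furan-3-yl)-2,6,10-trimethyltrideca-6,10-dienoic acid | OC(=O)[C@@H](C)CCC/C(C)=C/CC/C(C)=C/CCc1ccoc1 | intermediate
10 | methyl potassium malonate (potassium 3-methoxy-3-oxopropanoate) | COC(=O)CC(=O)[O-].[K+] | starting material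
11 | (2S,6E,10E)-13-(furan-3-yl)-1-(1H-imidazol-1-yl)-2,6,10-trimethyltrideca-6,10-dien-1-one (acyl imidazolide) | O=C([C@@H](C)CCC/C(C)=C/CC/C(C)=C/CCc1ccoc1)n1ccnc1 | intermediate (not isolated)
12 | methyl (4S,8E,12E)-15-(furan-3-yl)-4,8,12-trimethyl-3-oxopentadeca-8,12-dienoate | COC(=O)CC(=O)[C@@H](C)CCC/C(C)=C/CC/C(C)=C/CCc1ccoc1 | intermediate
13 | methyl (3R,4S,8E,12E)-15-(furan-3-yl)-3-hydroxy-4,8,12-trimethylpentadeca-8,12-dienoate | COC(=O)C[C@@H](O)[C@@H](C)CCC/C(C)=C/CC/C(C)=C/CCc1ccoc1 | intermediate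
14 | dilithium enolate alkoxide of 13 (lithium ester enolate at C1/C2, lithium alkoxide at C3) | [Li]OC(OC)=C[C@@H](O[Li])[C@@H](C)CCC/C(C)=C/CC/C(C)=C/CCc1ccoc1 | intermediate (not isolated)
15 | methyl (2S,3S,4S,8E,12E)-15-(furan-3-yl)-2,3-dihydroxy-4,8,12-trimethylpentadeca-8,12-dienoate (anti diol) | COC(=O)[C@@H](O)[C@@H](O)[C@@H](C)CCC/C(C)=C/CC/C(C)=C/CCc1ccoc1 | intermediate
16 | propanoyl chloride | CCC(=O)Cl | starting material
17 | methyl (4S,5S)-2,2-dibutyl-5-[(2S,6E,10E)-13-(furan-3-yl)-6,10-dimethyltrideca-6,10-dien-2-yl]-1,3,2-dioxastannolane-4-carboxylate | COC(=O)[C@H]1O[Sn](CCCC)(CCCC)O[C@H]1[C@@H](C)CCC/C(C)=C/CC/C(C)=C/CCc1ccoc1 | intermediate (not isolated)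
18 | methyl (2S,3S,4S,8E,12E)-15-(furan-3-yl)-3-hydroxy-4,8,12-trimethyl-2-(propanoyloxy)pentadeca-8,12-dienoate | COC(=O)[C@@H](OC(=O)CC)[C@@H](O)[C@@H](C)CCC/C(C)=C/CC/C(C)=C/CCc1ccoc1 | intermediate
19 | methyl (2S,3S,4S,8E,12E)-15-(furan-3-yl)-4,8,12-trimethyl-2-(propanoyloxy)-3-[(triethylsilyl)oxy]pentadeca-8,12-dienoate | COC(=O)[C@@H](OC(=O)CC)[C@@H](O[Si](CC)(CC)CC)[C@@H](C)CCC/C(C)=C/CC/C(C)=C/CCc1ccoc1 | intermediate
20 | (5S)-5-[(1S,2S,6E,10E)-13-(furan-3-yl)-2,6,10-trimethyl-1-[(triethylsilyl)oxy]trideca-6,10-dien-1-yl]-4-hydroxy-3-methylfuran-2(5H)-one | O=C1O[C@@H]([C@@H](O[Si](CC)(CC)CC)[C@@H](C)CCC/C(C)=C/CC/C(C)=C/CCc2ccoc2)C(O)=C1C | intermediate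
21 | hexadecanoyl chloride | CCCCCCCCCCCCCCCC(=O)Cl | starting material
22 | (2S)-2-[(1S,2S,6E,10E)-13-(furan-3-yl)-2,6,10-trimethyl-1-[(triethylsilyl)oxy]trideca-6,10-dien-1-yl]-4-methyl-5-oxo-2,5-dihydrofuran-3-yl hexadecanoate | O=C1O[C@@H]([C@@H](O[Si](CC)(CC)CC)[C@@H](C)CCC/C(C)=C/CC/C(C)=C/CCc2ccoc2)C(OC(=O)CCCCCCCCCCCCCCC)=C1C | intermediate
23 | (2S)-2-[(1S,2S,6E,10E)-13-(furan-3-yl)-1-hydroxy-2,6,10-trimethyltrideca-6,10-dien-1-yl]-4-methyl-5-oxo-2,5-dihydrofuran-3-yl hexadecanoate | O=C1O[C@@H]([C@@H](O)[C@@H](C)CCC/C(C)=C/CC/C(C)=C/CCc2ccoc2)C(OC(=O)CCCCCCCCCCCCCCC)=C1C | intermediate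
24 | (2S)-2-[(1S,2S,6E,10E)-13-(furan-3-yl)-2,6,10-trimethyl-1-[(trifluoromethanesulfonyl)oxy]trideca-6,10-dien-1-yl]-4-methyl-5-oxo-2,5-dihydrofuran-3-yl hexadecanoate | O=C1O[C@@H]([C@@H](OS(=O)(=O)C(F)(F)F)[C@@H](C)CCC/C(C)=C/CC/C(C)=C/CCc2ccoc2)C(OC(=O)CCCCCCCCCCCCCCC)=C1C | intermediate (not isolated)
25 | (2E)-2-[(2S,6E,10E)-13-(furan-3-yl)-2,6,10-trimethyltrideca-6,10-dien-1-ylidene]-4-methyl-5-oxo-2,5-dihydrofuran-3-yl hexadecanoate (CNP0269639.1) | CCCCCCCCCCCCCCCC(=O)OC1=C(C)C(=O)O/C1=C/[C@@H](C)CCC/C(C)=C/CC/C(C)=C/CCc1ccoc1 | target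

**Step count**
Total: 15 steps. Longest linear sequence: 14 steps (steps 2 to 15, from farnesyl acetate 3); step 1 is a one-step side branch.

**Steps most likely to fail**

1. Step 15 (prepared by step 14). Once O6 is free, the palmitoyl group may move from O4 to O6 through a six-membered transition state. The elimination may also leave the concerted anti pathway for a carbanion pathway that loses the erythro information and drifts to the Z alkene.
Fallback, setting out from 20: O4 is masked as an allyl ether and the palmitoyl group is put on last. Mitsunobu O-allylation (allyl alcohol, PPh3, diisopropyl azodicarboxylate, THF) should give the 4-allyloxy butenolide silyl ether F1. HF·pyridine then frees the C6 alcohol F2, which has no acyl group to migrate. Tf2O/pyridine should give the (E)-4-allyloxy-5-alkylidene butenolide F3; the alkoxy group makes C5–H less acidic than an acyloxy group does, which favours the concerted anti pathway. Pd(PPh3)4 with morpholine (Tsuji–Trost deallylation) releases the (E)-5-alkylidene tetronic acid F4, and acylation with 21 and Et3N returns to the route at 25.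

2. Step 12. Proton removal at C5 instead of the propanoate CH2 would epimerise C5 or expel the C6 silyloxide. Alternatively, attack on the methyl ester may be too slow, so that the propanoate is simply cleaved.
Fallback, setting out from 15: the C3–C4 bond is made intermolecularly and the ring is closed by lactonisation. 2,2-Dimethoxypropane with pyridinium p-toluenesulfonate should give the cis-acetonide ester F5. Crossed Claisen condensation with the lithium enolate of methyl propanoate (LiN(iPr)2, THF, −78 °C) gives the α-methyl β-keto ester F6. Aqueous AcOH removes the acetonide, and K2CO3 in MeOH lactonises O5 onto the ester (five-membered closure, the classical γ-hydroxy β-keto ester route to tetronic acids) to give the 5-(1-hydroxyalkyl)tetronic acid F7. Acylation of the acidic O4 with one equivalent of 21 and Et3N at −40 °C returns to the route at 23.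

3. Step 10. Regioselection between O5 and O6 may be incomplete, or the propanoyl group may migrate to O6, which would put the acyl group on the wrong oxygen for the Dieckmann closure.
Fallback, setting out from 13: the two oxygens are differentiated by construction. Et3SiOTf/2,6-lutidine gives the β-silyloxy ester F8. Enolate oxidation (NaN(SiMe3)2, THF, −78 °C, then the oxaziridine of step 9) should give mainly the anti α-hydroxy β-silyloxy ester F9; any syn isomer would be removed by chromatography. Acylation with 16, pyridine and 4-(dimethylamino)pyridine returns to the route at 19.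

**Further compounds**
F1 | step 15 | (5S)-5-[(1S,2S,6E,10E)-13-(furan-3-yl)-2,6,10-trimethyl-1-[(triethylsilyl)oxy]trideca-6,10-dien-1-yl]-3-methyl-4-(prop-2-en-1-yloxy)furan-2(5H)-one | O=C1O[C@@H]([C@@H](O[Si](CC)(CC)CC)[C@@H](C)CCC/C(C)=C/CC/C(C)=C/CCc2ccoc2)C(OCC=C)=C1C
F2 | step 15 | (5S)-5-[(1S,2S,6E,10E)-13-(furan-3-yl)-1-hydroxy-2,6,10-trimethyltrideca-6,10-dien-1-yl]-3-methyl-4-(prop-2-en-1-yloxy)furan-2(5H)-one | O=C1O[C@@H]([C@@H](O)[C@@H](C)CCC/C(C)=C/CC/C(C)=C/CCc2ccoc2)C(OCC=C)=C1C
F3 | step 15 | (5E)-5-[(2S,6E,10E)-13-(furan-3-yl)-2,6,10-trimethyltrideca-6,10-dien-1-ylidene]-3-methyl-4-(prop-2-en-1-yloxy)furan-2(5H)-one | C=CCOC1=C(C)C(=O)O/C1=C/[C@@H](C)CCC/C(C)=C/CC/C(C)=C/CCc1ccoc1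
F4 | step 15 | (5E)-5-[(2S,6E,10E)-13-(furan-3-yl)-2,6,10-trimethyltrideca-6,10-dien-1-ylidene]-4-hydroxy-3-methylfuran-2(5H)-one | OC1=C(C)C(=O)O/C1=C/[C@@H](C)CCC/C(C)=C/CC/C(C)=C/CCc1ccoc1
F5 | step 12 | methyl (4S,5S)-5-[(2S,6E,10E)-13-(furan-3-yl)-6,10-dimethyltrideca-6,10-dien-2-yl]-2,2-dimethyl-1,3-dioxolane-4-carboxylate | COC(=O)[C@H]1OC(C)(C)O[C@H]1[C@@H](C)CCC/C(C)=C/CC/C(C)=C/CCc1ccoc1
F6 | step 12 | methyl 3-[(4S,5S)-5-[(2S,6E,10E)-13-(furan-3-yl)-6,10-dimethyltrideca-6,10-dien-2-yl]-2,2-dimethyl-1,3-dioxolan-4-yl]-2-methyl-3-oxopropanoate (both C2 epimers) | COC(=O)C(C)C(=O)[C@H]1OC(C)(C)O[C@H]1[C@@H](C)CCC/C(C)=C/CC/C(C)=C/CCc1ccoc1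
F7 | step 12 | (5S)-5-[(1S,2S,6E,10E)-13-(furan-3-yl)-1-hydroxy-2,6,10-trimethyltrideca-6,10-dien-1-yl]-4-hydroxy-3-methylfuran-2(5H)-one | O=C1O[C@@H]([C@@H](O)[C@@H](C)CCC/C(C)=C/CC/C(C)=C/CCc2ccoc2)C(O)=C1C
F8 | step 10 | methyl (3R,4S,8E,12E)-15-(furan-3-yl)-4,8,12-trimethyl-3-[(triethylsilyl)oxy]pentadeca-8,12-dienoate | COC(=O)C[C@@H](O[Si](CC)(CC)CC)[C@@H](C)CCC/C(C)=C/CC/C(C)=C/CCc1ccoc1
F9 | step 10 | methyl (2S,3S,4S,8E,12E)-15-(furan-3-yl)-2-hydroxy-4,8,12-trimethyl-3-[(triethylsilyl)oxy]pentadeca-8,12-dienoate | COC(=O)[C@@H](O)[C@@H](O[Si](CC)(CC)CC)[C@@H](C)CCC/C(C)=C/CC/C(C)=C/CCc1ccoc1
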